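**Retrosynthetic overview**

- The target is released last by methanolysis of an aryl acetate that masks the C8 phenol of the (3R)-lactone.
- The route rests on lactone ring B (C1, O2, C3, C4, C4a, C8a). C4a is the one free ortho C–H of 2-acetoxybenzoic acid, which supplies ring A and C1. C4 and C3 are the terminal CH2=CH of a linear C19 triene, whose other two alkenes become the (1E,3E)-heptadecadienyl chain.
- Ring B is the only ring formed. It is closed by a palladium-catalysed oxidative annulation that makes C4–C4a (C–H activation, alkene insertion) and C3–O2 (carboxylate capture of the allylpalladium), and sets C3 as R under ligand control.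
- The triene, (3E,5E)-nonadeca-1,3,5-triene, is made from tetradecanal by Horner-Wadsworth-Emmons dienoate formation, DIBAL-H reduction, MnO2 oxidation and Wittig methylenation.

Key step: step 5

Remark: benzoquinone is avoided as oxidant because it is a Diels-Alder dienophile toward the terminal diene of triene 8, so O2 is used; molecular sieves take up the water formed so that the acetate of 9 is not hydrolysed; the amino acid ligand is taken from whichever series screening shows to lead to the 3R lactone.

**Route**

Step 1
Reactants: 1 tetradecanal; 2 triethyl 4-phosphonocrotonate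
Product: 3 ethyl (2E,4E)-octadeca-2,4-dienoate
Conditions: LiOH·H2O (1.1 equiv), 4 Å MS, THF, reflux
Reagents that add atoms: none
Why: Horner-Wadsworth-Emmons olefination through the phosphonate-stabilized carbanion should give the new C4=C5 alkene mainly E while the 2E alkene comes with the reagent; any minor 4Z isomer is removed by chromatography or equilibrated with a trace of iodine.

Step 2
Reactants: 3 ethyl (2E,4E)-octadeca-2,4-dienoate
Product: 4 (2E,4E)-octadeca-2,4-dien-1-ol
Conditions: i-Bu2AlH (DIBAL-H, 2.2 equiv), CH2Cl2, -78 °C; aq. potassium sodium tartrate
Reagents that add atoms: none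
Why: DIBAL-H reduces the conjugated ester in a 1,2 sense to the primary dienylic alcohol at low temperature and leaves the diene and its geometry alone.

Step 3
Reactants: 4 (2E,4E)-octadeca-2,4-dien-1-ol
Product: 5 (2E,4E)-octadeca-2,4-dienal
Conditions: activated MnO2 (10 equiv), CH2Cl2, rt
Reagents that add atoms: none
Why: Manganese dioxide oxidation is selective for allylic alcohols, stops at the aldehyde and runs under neutral conditions, so the 2E,4E geometry should be kept.

Step 4
Reactants: 5 (2E,4E)-octadeca-2,4-dienal; 6 methyltriphenylphosphonium bromide
Product: 8 (3E,5E)-nonadeca-1,3,5-triene, via methylenetriphenylphosphorane 7 (not isolated)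
Conditions: 6 (1.3 equiv), KOtBu (1.25 equiv), THF, 0 °C; then 5, 0 °C to rt
Reagents that add atoms: none
Why: Wittig methylenation with the non-stabilized ylide adds 1,2 to the dienal and creates only a terminal =CH2, so no new alkene geometry arises; the triene is kept cold under argon and used promptly.

Step 5
Reactants: 8 (3E,5E)-nonadeca-1,3,5-triene (1.5 equiv); 9 2-acetoxybenzoic acid
Product: 10 (3R)-3-[(1E,3E)-heptadeca-1,3-dien-1-yl]-1-oxo-3,4-dihydro-1H-isochromen-8-yl acetate
Conditions: Pd(OAc)2 (10 mol %), N-acetyl-tert-leucine (20 mol %, the enantiomer that delivers (3R)-10), KHCO3 (0.5 equiv), O2 (1 atm), 4 Å MS, t-AmOH, 60 °C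
Reagents that add atoms: none
Why: Proposed new method: carboxylate-directed concerted metalation-deprotonation by divalent palladium at C6–H of 9, its only free ortho C–H and the future C4a, gives a catalyst-bound five-membered aryl palladacycle, which inserts the terminal alkene of 8 with the aryl group going to the CH2 terminus (C4–C4a) and leaves an η3-allylpalladium conjugated with the remaining alkene; the tethered carboxylate then forms C3–O2 and O2 reoxidizes the zerovalent palladium released. The closest known reaction types are the carboxylate-directed ortho C–H olefination of benzoic acids with Pd(OAc)2, a mono-N-protected amino acid and O2, and the racemic heteroannulation of 1,3-dienes with 2-iodobenzoic acids by zerovalent palladium, which passes through the same allylpalladium carboxylate; their merger in an enantioselective C–H form has not been shown. Ring B closes by attack of the carboxylate oxygen on the near allyl terminus, a six-membered closure that leaves the rest of the allyl unit exocyclic (6-exo), whereas the far termini would need eight- or ten-membered rings. C3, the only new stereocentre, is set under catalyst control: the chiral amino acid ligand held κ2-N,O on palladium selects the alkene face in the syn migratory insertion, and the stereospecific C–O bond formation passes that choice on to C3, so the ligand antipode that leads to 3R is kept after screening. The step needs site selectivity (9 has one ortho C–H, and the monosubstituted alkene of 8 is the least hindered and gives the most delocalized allyl), retention of geometry (the syn,syn allyl delivers the 1E,3E diene) and C–O bond formation faster than β-hydride loss from C4, which the intramolecular carboxylate should secure. Moderate temperature and fast aerobic reoxidation are meant to keep zerovalent palladium from re-ionizing the dienylic C3–O2 bond of 10.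

Step 6
Reactants: 10 (3R)-3-[(1E,3E)-heptadeca-1,3-dien-1-yl]-1-oxo-3,4-dihydro-1H-isochromen-8-yl acetate
Product: 11 (3R)-3-[(1E,3E)-heptadeca-1,3-dien-1-yl]-8-hydroxy-3,4-dihydro-1H-isochromen-1-one (target)
Conditions: K2CO3 (0.2 equiv), MeOH/THF, 0 °C; pH 6 phosphate buffer
Reagents that add atoms: none
Why: Base-catalysed transesterification (methanolysis) cleaves the aryl acetate, a much better acyl donor than the lactone, and the freed C8 phenol then hydrogen-bonds to and deactivates the C1 carbonyl; no bond to C3 is touched, so the 3R configuration should be kept.

**Compound list**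

1 | tetradecanal | CCCCCCCCCCCCCC=O | starting material
2 | triethyl 4-phosphonocrotonate (ethyl (2E)-4-(diethoxyphosphoryl)but-2-enoate) | CCOC(=O)/C=C/CP(=O)(OCC)OCC | starting material
3 | ethyl (2E,4E)-octadeca-2,4-dienoate | CCCCCCCCCCCCC/C=C/C=C/C(=O)OCC | intermediate
4 | (2E,4E)-octadeca-2,4-dien-1-ol | CCCCCCCCCCCCC/C=C/C=C/CO | intermediate
5 | (2E,4E)-octadeca-2,4-dienal | CCCCCCCCCCCCC/C=C/C=C/C=O | intermediate
6 | methyltriphenylphosphonium bromide | [Br-].C[P+](c1ccccc1)(c1ccccc1)c1ccccc1 | starting material
7 | methylenetriphenylphosphorane | C=P(c1ccccc1)(c1ccccc1)c1ccccc1 | intermediate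
8 | (3E,5E)-nonadeca-1,3,5-triene | CCCCCCCCCCCCC/C=C/C=C/C=C | intermediate
9 | 2-acetoxybenzoic acid | CC(=O)Oc1ccccc1C(=O)O | starting material
10 | (3R)-3-[(1E,3E)-heptadeca-1,3-dien-1-yl]-1-oxo-3,4-dihydro-1H-isochromen-8-yl acetate | CCCCCCCCCCCCC/C=C/C=C/[C@H]1Cc2cccc(OC(C)=O)c2C(=O)O1 | intermediate
11 | (3R)-3-[(1E,3E)-heptadeca-1,3-dien-1-yl]-8-hydroxy-3,4-dihydro-1H-isochromen-1-one | CCCCCCCCCCCCC/C=C/C=C/[C@H]1Cc2cccc(O)c2C(=O)O1 | target

**Step count**

Total steps: 6. Longest linear sequence: 6 steps (1 → 3 → 4 → 5 → 8 → 10 → 11).

**Steps most likely to fail**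

Step 5 (proposed new method). Several processes may defeat it:
- weak facial discrimination by the amino acid ligand at alkene insertion, giving low enantiomeric purity;
- β-hydride loss from C4 in place of C–O bond formation;
- acetyl transfer or hydrolysis in 9, freeing a chelating salicylate that slows catalysis;
- re-ionization of the dienylic C3–O2 bond by zerovalent palladium, eroding the configuration at C3;
- autoxidation or oligomerization of the triene under O2.

The fallback uses known chemistry, sets out from 3 and comes back at 11. Ester 3 is converted with MeNH(OMe)·HCl and i-PrMgCl (THF, -20 °C) into the Weinreb amide (2E,4E)-N-methoxy-N-methyloctadeca-2,4-dienamide F1. Commercial 2,2,5-trimethyl-4H-1,3-benzodioxin-4-one F2 is lithiated at its benzylic methyl group (LiN(i-Pr)2, 2.1 equiv, THF, -78 °C) and acylated with F1, with a short contact time at -78 °C to hold back conjugate addition. This should give the ketone 2,2-dimethyl-5-[(3E,5E)-2-oxononadeca-3,5-dien-1-yl]-4H-1,3-benzodioxin-4-one F3. Corey-Bakshi-Shibata reduction ((S)-Me-CBS oxazaborolidine, catecholborane, toluene, -78 °C), with the dienyl group expected to act as the large substituent, should give 5-[(2R,3E,5E)-2-hydroxynonadeca-3,5-dien-1-yl]-2,2-dimethyl-4H-1,3-benzodioxin-4-one F4. With NaH (1.1 equiv, THF, 0 °C; aq. NH4Cl) the alkoxide opens the dioxinone with loss of acetone, which closes ring B and frees the C8 phenol in one operation to give 11.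

Step 6. Methoxide may attack the lactone carbonyl and open ring B to the methyl ester, or base may be consumed in side reactions at the dienylic carboxylate before the acetate is fully cleaved. The fallback sets out from 10 and comes back at 11, and accepts ring opening instead of avoiding it. Exhaustive saponification (LiOH, 3 equiv, THF/H2O, 0 °C to rt) cleaves both the acetate and the lactone by acyl–oxygen fission. Acidification to pH 4–5 (NaH2PO4) gives the seco acid 2-hydroxy-6-[(2R,3E,5E)-2-hydroxynonadeca-3,5-dien-1-yl]benzoic acid F5. F5 should close back to the six-membered lactone 11 on standing, or with EDC·HCl in CH2Cl2. C3 keeps its configuration because no bond to it is broken.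

Step 1. Incomplete E-selectivity at the new C4=C5 bond would carry a geometric isomer through to the end that is hard to separate. The fallback sets out from 1 and comes back at 3, and builds the two alkenes one at a time with stabilized ylides. Tetradecanal 1 and Ph3P=CHCHO (1.05 equiv, toluene, 80 °C) should give (E)-hexadec-2-enal F6. F6 and Ph3P=CHCO2Et (CH2Cl2, rt) should then give 3 with high E-selectivity at each stage.

**Further compounds**

F1 | step 5 | (2E,4E)-N-methoxy-N-methyloctadeca-2,4-dienamide | CCCCCCCCCCCCC/C=C/C=C/C(=O)N(C)OC
F2 | step 5 | 2,2,5-trimethyl-4H-1,3-benzodioxin-4-one | Cc1cccc2OC(C)(C)OC(=O)c12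
F3 | step 5 | 2,2-dimethyl-5-[(3E,5E)-2-oxononadeca-3,5-dien-1-yl]-4H-1,3-benzodioxin-4-one | CCCCCCCCCCCCC/C=C/C=C/C(=O)Cc1cccc2OC(C)(C)OC(=O)c12
F4 | step 5 | 5-[(2R,3E,5E)-2-hydroxynonadeca-3,5-dien-1-yl]-2,2-dimethyl-4H-1,3-benzodioxin-4-one | CCCCCCCCCCCCC/C=C/C=C/[C@H](O)Cc1cccc2OC(C)(C)OC(=O)c12
F5 | step 6 | 2-hydroxy-6-[(2R,3E,5E)-2-hydroxynonadeca-3,5-dien-1-yl]benzoic acid | CCCCCCCCCCCCC/C=C/C=C/[C@H](O)Cc1cccc(O)c1C(=O)O
F6 | step 1 | (E)-hexadec-2-enal | CCCCCCCCCCCCC/C=C/C=O
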